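**Strategy**

The oxolane is taken apart at both C–O bonds: its four carbons (C2–C5) come from a 3,4-diarylcyclobutane-1,2-dicarboxylate, and the ring oxygen from water. Anodic oxidation breaks the strained bond between the two aryl-bearing carbons and inserts the oxygen, expanding the four-membered carbocycle to the five-membered ether and setting C2 and C5 in one operation. The step exploits the meso symmetry of the target: O1 sits between two equivalent para-oxygenated benzylic carbons (C2, C5), while C3 and C4 are cis. Only this cis pair must be preset, which a photocycloaddition of a symmetrical stilbene to maleic anhydride does; the aryl-carbon configuration of the cyclobutane is irrelevant, since the step is stereoconvergent.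

Key step: step 4

Remark on the chemistry: the four stereodescriptors of the target describe a meso compound. With oxolane numbering O1, C2/C5 (aryl) and C3/C4 (hydroxymethyl), the aryl groups are cis to each other, the hydroxymethyl groups are cis to each other, and each aryl is trans to its neighbouring hydroxymethyl. Only relative configuration has to be controlled; chiral intermediates are racemic and drawn as one enantiomer.

**Route**

Step 1
Reactants: 1 4-(benzyloxy)-3,5-dimethoxybenzaldehyde (two molecules)
Product: 2 (E)-1,2-bis[4-(benzyloxy)-3,5-dimethoxyphenyl]ethene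
Conditions: TiCl4, Zn, THF, reflux
Reagents that add atoms: none
Why: McMurry reductive coupling of an electron-rich aryl aldehyde on low-valent titanium should give the symmetrical stilbene, mainly as the E isomer, and the alkene geometry has no bearing on the stereocentres of the target.

Step 2
Reactants: 2 (E)-1,2-bis[4-(benzyloxy)-3,5-dimethoxyphenyl]ethene; 3 maleic anhydride (excess)
Product: 4 6,7-bis[4-(benzyloxy)-3,5-dimethoxyphenyl]-3-oxabicyclo[3.2.0]heptane-2,4-dione, cis ring fusion, the two aryl groups trans to each other (racemic)
Conditions: hν (365 nm), degassed PhH, rt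
Reagents that add atoms: none
Why: [2+2] photocycloaddition of the excited electron-rich stilbene with the electron-poor alkene through their exciplex should give the cyclobutane, the cyclic anhydride forcing the two carboxyl carbons cis (the later C3/C4 relationship), while the aryl-carbon configuration, trans from the E-stilbene, is of no consequence because step 4 erases it.

Step 3
Reactants: 4 the cis-fused cyclobutane anhydride
Product: 5 dimethyl 3,4-bis[4-(benzyloxy)-3,5-dimethoxyphenyl]cyclobutane-1,2-dicarboxylate, ester groups cis, aryl groups trans (racemic)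
Conditions: MeOH, H2SO4 (cat.), reflux
Reagents that add atoms: methanol (SMILES: CO), two molecules
Why: Acid-catalysed methanolysis of the anhydride followed by Fischer esterification of the half-ester should give the cis-diester without enolisation of the α-carbons, and it removes the carboxylic acid that would otherwise lactonise onto a benzylic cation in step 4.

Step 4
Reactants: 5 the cis-diester cyclobutane
Product: 7 dimethyl (2R,3R,4S,5S)-2,5-bis[4-(benzyloxy)-3,5-dimethoxyphenyl]oxolane-3,4-dicarboxylate (meso), via ring-opened hydroxy benzylic cation 6 (not isolated)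
Conditions: graphite felt anode, Pt cathode, divided cell, LiClO4 (0.1 M), MeCN/H2O (19:1), constant current, 2.2 F/mol, rt, anolyte aged 30 min
Reagents that add atoms: water (SMILES: O)
Why: Proposed new method: anodic one-electron oxidation of a trialkoxyaryl ring should give a radical cation in which the strained, doubly benzylic C3–C4 bond of the cyclobutane breaks to a distonic 1,4-radical cation; water captures the cationic benzylic carbon, the remaining benzylic radical is oxidised at the anode to cation 6, and the new hydroxyl closes onto it, so that one oxygen atom is inserted between the two aryl-bearing carbons and the four-membered carbocycle becomes the oxolane. The closest known reaction types are the anodic and photoredox 1,3-difunctionalisation of arylcyclopropanes through their radical cations, the electron-transfer photooxygenation of 1,2-diarylcyclobutanes to 1,2-dioxanes, and the anodic dimerisation of propenylarenes in wet acetonitrile to 2,5-diaryloxolanes. The oxolane closes by 5-exo-trig attack of the hydroxyl on the benzylic cation. Both new stereocentres (C2 and C5) are controlled by the untouched cis pair C3/C4: each aryl group settles trans to its neighbouring ester, which places the aryl groups cis to each other, and the acid generated in the anolyte lets the two para-alkoxybenzylic C–O bonds ionise reversibly so that kinetic epimers converge on this isomer. Because both aryl-bearing carbons pass through planar intermediates the step is stereoconvergent, any aryl-carbon epimer of 5 giving the same product. The step needs cleavage of the aryl-flanked ring bond in preference to cycloreversion into two cinnamate units and to benzylic C–H oxidation, which the ring strain, the two para-alkoxyaryl donors, the electron-poor ester-bearing carbons and the large excess of water should secure.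

Step 5
Reactants: 7 the meso oxolane diester
Product: 8 [(2R,3S,4R,5S)-2,5-bis[4-(benzyloxy)-3,5-dimethoxyphenyl]oxolane-3,4-diyl]dimethanol (meso)
Conditions: LiAlH4, THF, 0 °C to rt
Reagents that add atoms: none
Why: Hydride reduction of both esters with LiAlH4 should be faster than any enolisation, so the cis C3/C4 pair and the benzylic centres are retained, and the benzyl ethers and the ring ether are inert.

Step 6
Reactants: 8 the bis(benzyl ether) diol
Product: 9 [(2R,3S,4R,5S)-2,5-bis(4-hydroxy-3,5-dimethoxyphenyl)oxolane-3,4-diyl]dimethanol (meso; target CNP0170897.5)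
Conditions: H2 (1 atm), Pd/C (10% Pd on carbon), EtOAc/MeOH, rt
Reagents that add atoms: none
Why: Hydrogenolysis of the two aryl benzyl ethers over Pd/C in a neutral solvent should be much faster than cleavage of the ring's benzylic C–O bonds and frees both phenols without touching a stereocentre.

**Compound list**

1 | 4-(benzyloxy)-3,5-dimethoxybenzaldehyde | COc1cc(C=O)cc(OC)c1OCc1ccccc1 | starting material
2 | (E)-1,2-bis[4-(benzyloxy)-3,5-dimethoxyphenyl]ethene | COc1cc(/C=C/c2cc(OC)c(OCc3ccccc3)c(OC)c2)cc(OC)c1OCc1ccccc1 | intermediate
3 | maleic anhydride (furan-2,5-dione) | O=C1OC(=O)C=C1 | starting material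
4 | 6,7-bis[4-(benzyloxy)-3,5-dimethoxyphenyl]-3-oxabicyclo[3.2.0]heptane-2,4-dione, cis-fused, aryl groups trans (racemic, one enantiomer drawn) | O=C1OC(=O)[C@@H]2[C@H]1[C@@H](c1cc(OC)c(OCc3ccccc3)c(OC)c1)[C@@H]2c1cc(OC)c(OCc2ccccc2)c(OC)c1 | intermediate
5 | dimethyl 3,4-bis[4-(benzyloxy)-3,5-dimethoxyphenyl]cyclobutane-1,2-dicarboxylate, esters cis, aryl groups trans (racemic, one enantiomer drawn) | COC(=O)[C@@H]1[C@H](C(=O)OC)[C@@H](c2cc(OC)c(OCc3ccccc3)c(OC)c2)[C@@H]1c1cc(OC)c(OCc2ccccc2)c(OC)c1 | intermediate
6 | ring-opened hydroxy benzylic cation: dimethyl 2-{[4-(benzyloxy)-3,5-dimethoxyphenyl](hydroxy)methyl}-3-{[4-(benzyloxy)-3,5-dimethoxyphenyl]methyliumyl}butanedioate, meso-type 2,3-relationship kept from 5, carbinol carbon as both epimers | OC(c1cc(OC)c(OCc2ccccc2)c(OC)c1)[C@@H](C(=O)OC)[C@@H](C(=O)OC)[CH+]c1cc(OC)c(OCc2ccccc2)c(OC)c1 | intermediate (not isolated)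
7 | dimethyl (2R,3R,4S,5S)-2,5-bis[4-(benzyloxy)-3,5-dimethoxyphenyl]oxolane-3,4-dicarboxylate (meso: aryls cis, esters cis, aryl trans to neighbouring ester) | COc1cc([C@H]2O[C@@H](c3cc(OC)c(OCc4ccccc4)c(OC)c3)[C@H](C(=O)OC)[C@@H]2C(=O)OC)cc(OC)c1OCc1ccccc1 | intermediate
8 | [(2R,3S,4R,5S)-2,5-bis[4-(benzyloxy)-3,5-dimethoxyphenyl]oxolane-3,4-diyl]dimethanol (meso) | COc1cc([C@H]2O[C@@H](c3cc(OC)c(OCc4ccccc4)c(OC)c3)[C@H](CO)[C@@H]2CO)cc(OC)c1OCc1ccccc1 | intermediate
9 | [(2R,3S,4R,5S)-2,5-bis(4-hydroxy-3,5-dimethoxyphenyl)oxolane-3,4-diyl]dimethanol (meso) | COc1cc([C@H]2O[C@@H](c3cc(OC)c(O)c(OC)c3)[C@H](CO)[C@@H]2CO)cc(OC)c1O | target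

**Step count and risks**

Total step count: 6. Longest linear sequence: 6 steps (1 → 2 → 4 → 5 → 7 → 8 → 9).

Steps most likely to fail:

1. Step 4 (proposed new method). The radical cation may fragment across the ring into two cinnamate units (retro-[2+2]). The benzylic cation may be captured by the neighbouring aryl ring (Friedel–Crafts closure to an aryltetralin) or lose the α-ester proton. The product may be oxidised further at its benzylic C–H bonds, and the acid-mediated convergence of the benzylic epimers may be incomplete. The fallback uses known reaction types and reaches the oxolane by a ring expansion followed by a ring contraction. It sets out from 5: photoinduced electron-transfer oxygenation (9,10-dicyanoanthracene, O2, hν, MeCN) should insert dioxygen into the same aryl-flanked bond and give the six-membered peroxide dimethyl 3,6-bis[4-(benzyloxy)-3,5-dimethoxyphenyl]-1,2-dioxane-4,5-dicarboxylate F1 (esters cis, each aryl trans to its neighbouring ester; other C3/C6 epimers are tolerated). PPh3 (PhMe, 60 °C) should then excise one peroxide oxygen through a phosphonium alkoxide with inversion at one benzylic carbon, contracting the ring to the 2-epimer of 7, dimethyl 2,5-trans-bis[4-(benzyloxy)-3,5-dimethoxyphenyl]oxolane-3,4-cis-dicarboxylate F2. BF3·OEt2 (cat.) in CH2Cl2 at −20 °C should epimerise the benzylic centre whose aryl is cis to its ester by reversible ionisation, and the route is rejoined at 7.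

2. Step 2. The excited stilbene and maleic anhydride may relax by full electron transfer and back-transfer without bond formation; the stilbene may only isomerise or dimerise with itself; the pair may copolymerise. The fallback replaces the crossed cycloaddition by a templated homodimerisation of known type and sets out from 1. Knoevenagel–Doebner condensation with malonic acid (pyridine, piperidine, 90 °C) should give (E)-3-[4-(benzyloxy)-3,5-dimethoxyphenyl]prop-2-enoic acid F3. Two molecules are esterified (DCC, DMAP, CH2Cl2) onto naphthalene-1,8-diol to give naphthalene-1,8-diyl bis{(E)-3-[4-(benzyloxy)-3,5-dimethoxyphenyl]prop-2-enoate} F4, which holds the two alkenes parallel and close. Irradiation (365 nm) should give by intramolecular [2+2] the template-bound cyclobutane F5 (naphthalene-1,8-diyl 3,4-bis[4-(benzyloxy)-3,5-dimethoxyphenyl]cyclobutane-1,2-dicarboxylate F5; esters cis, aryls cis, aryl trans to ester). MeOH, H2SO4 (cat.), reflux releases the template and gives dimethyl 3,4-cis-bis[4-(benzyloxy)-3,5-dimethoxyphenyl]cyclobutane-1,2-cis-dicarboxylate F6, the epimer of 5 at one aryl carbon. F6 takes the place of 5 in step 4, where both aryl carbons become planar, and the route is rejoined at 7.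

3. Step 6. Hydrogenolysis may go on from the aryl benzyl ethers to the two benzylic C–O bonds of the oxolane, which are themselves benzylic ethers para to an oxygen donor, and open the ring. The fallback removes the benzyl groups by a Lewis acid before the esters are reduced, at a stage where the neighbouring esters disfavour ionisation of the ring C–O bonds. It sets out from 7: BCl3 with pentamethylbenzene as cation scavenger (CH2Cl2, −78 °C) should give dimethyl 2,5-bis(4-hydroxy-3,5-dimethoxyphenyl)oxolane-3,4-dicarboxylate F7 (meso). LiAlH4 (excess, THF, 0 °C to rt) then reduces both esters and the route is rejoined at 9.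

**Further compounds**

F1 | step 4 | dimethyl 3,6-bis[4-(benzyloxy)-3,5-dimethoxyphenyl]-1,2-dioxane-4,5-dicarboxylate, esters cis, aryls cis, aryl trans to neighbouring ester (meso) | COc1cc([C@H]2OO[C@@H](c3cc(OC)c(OCc4ccccc4)c(OC)c3)[C@H](C(=O)OC)[C@@H]2C(=O)OC)cc(OC)c1OCc1ccccc1
F2 | step 4 | dimethyl 2,5-trans-bis[4-(benzyloxy)-3,5-dimethoxyphenyl]oxolane-3,4-cis-dicarboxylate, the 2-epimer of 7 (racemic, one enantiomer drawn) | COc1cc([C@@H]2O[C@@H](c3cc(OC)c(OCc4ccccc4)c(OC)c3)[C@H](C(=O)OC)[C@@H]2C(=O)OC)cc(OC)c1OCc1ccccc1
F3 | step 2 | (E)-3-[4-(benzyloxy)-3,5-dimethoxyphenyl]prop-2-enoic acid | COc1cc(/C=C/C(=O)O)cc(OC)c1OCc1ccccc1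
F4 | step 2 | naphthalene-1,8-diyl bis{(E)-3-[4-(benzyloxy)-3,5-dimethoxyphenyl]prop-2-enoate} | O=C(/C=C/c1cc(OC)c(OCc2ccccc2)c(OC)c1)Oc1cccc2cccc(OC(=O)/C=C/c3cc(OC)c(OCc4ccccc4)c(OC)c3)c12
F5 | step 2 | naphthalene-1,8-diyl 3,4-bis[4-(benzyloxy)-3,5-dimethoxyphenyl]cyclobutane-1,2-dicarboxylate, esters cis, aryls cis, aryl trans to ester (meso) | O=C1Oc2cccc3cccc(OC(=O)[C@@H]4[C@H]1[C@@H](c1cc(OC)c(OCc5ccccc5)c(OC)c1)[C@H]4c1cc(OC)c(OCc4ccccc4)c(OC)c1)c23
F6 | step 2 | dimethyl 3,4-cis-bis[4-(benzyloxy)-3,5-dimethoxyphenyl]cyclobutane-1,2-cis-dicarboxylate, aryl trans to ester (meso) | COC(=O)[C@@H]1[C@H](C(=O)OC)[C@@H](c2cc(OC)c(OCc3ccccc3)c(OC)c2)[C@H]1c1cc(OC)c(OCc2ccccc2)c(OC)c1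
F7 | step 6 | dimethyl (2R,3R,4S,5S)-2,5-bis(4-hydroxy-3,5-dimethoxyphenyl)oxolane-3,4-dicarboxylate (meso) | COc1cc([C@H]2O[C@@H](c3cc(OC)c(O)c(OC)c3)[C@H](C(=O)OC)[C@@H]2C(=O)OC)cc(OC)c1O
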